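**Plan**

1. Numbering follows the target: dihydropyran O2–C1(OAc)–C11a–C4a–C4=C3; carbocycle C4a–C5–C6–C7(CH3)–C8–C9–C10–C11(=C19H2)–C11a; side chain C12–C17.
2. Cuts: C14=C15 (cross-metathesis) and C12–C13 (allylboration); then the dihydropyran itself (O2–C1 closed, O2–C3 taken from an oxirane); then C9–C10 and C11=C19 (ring-expanding Claisen rearrangement and methylenation of a seven-membered lactone); then C11a–C1 (enolate alkylation), the lactone C7–O bond (Baeyer–Villiger) and C4a–C4 (conjugate addition).
3. Forward order of rings: cyclohexenone, 3-alkenylcyclohexanone, oxepan-2-one, nine-membered carbocycle (Z-7,8 olefin and C19 methylene in place), 7,8-oxirane, and only then the dihydropyran, the last ring of all; acetates and the C13–C17 chain follow.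
4. Enabling feature: C4 carries two one-carbon arms (C3, C12) and lies two atoms (C4a, C11a) from C1, so an oxygen on either arm reaches C1 in a six-membered ring. A C3–O–C4 oxirane bearing the C12 formyl group is a strained isomer of a 2-substituted malondialdehyde; opening it releases an enol whose oxygen becomes O2, and the other arm stays as the C12 aldehyde (the arms are equivalent, so there is no regiochemical choice).
5. Stereochemistry: C4a from the (S)-BINAP/Rh conjugate addition; C11a by trans alkylation next to C4a; C7/C8 by Shi epoxidation (reagent control) of the Z olefin that the ring-constrained Claisen step delivers; C1 by kinetic acetylation of the lactol; C12 by Brown allylboration; 14E from cross-metathesis.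

Key step: step 12

Remarks on the chemistry:
- Atoms keep the target numbering given above in all intermediates.
- Compound 5 and the named reagents are taken as catalogue items.
- Compound 1 is racemic. The quaternary carbon made in step 1 becomes the trigonal C7 in step 6, so compounds 6 to 9 are carried as both epimers at that carbon and their SMILES leave it undefined.

Step 1
Reactants: 1 6-methylcyclohex-2-en-1-one (racemic); 2 acetaldehyde
Product: 3 6-(1-hydroxyethyl)-6-methylcyclohex-2-en-1-one (racemic, both diastereomers)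
Conditions: LiN(iPr)2, THF, −78 °C; then 2, −78 °C; aq. NH4Cl
Reagents that add atoms: none
Why: Kinetic α′-deprotonation gives the cross-conjugated lithium enolate, whose directed aldol addition to acetaldehyde creates the quaternary carbon (future C7), carried as both configurations because it becomes trigonal in step 6.

Step 2
Reactants: 3 6-(1-hydroxyethyl)-6-methylcyclohex-2-en-1-one
Product: 4 6-ethenyl-6-methylcyclohex-2-en-1-one (racemic)
Conditions: Burgess reagent, toluene, 50 °C
Reagents that add atoms: none
Why: Burgess dehydration (syn elimination of the sulfamate) can only take a hydrogen from the methyl group because the α-carbon is quaternary, so the 1-hydroxyethyl group becomes the vinyl group.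

Step 3
Reactants: 4 6-ethenyl-6-methylcyclohex-2-en-1-one; 5 tert-butyldimethyl{[2-(4,4,5,5-tetramethyl-1,3,2-dioxaborolan-2-yl)prop-2-en-1-yl]oxy}silane
Product: 6 (5S)-5-{3-[(tert-butyldimethylsilyl)oxy]prop-1-en-2-yl}-2-ethenyl-2-methylcyclohexan-1-one (both C2 epimers)
Conditions: [RhCl(cod)]2 (cat.), (S)-BINAP, KOH, aq. 1,4-dioxane, 60 °C
Reagents that add atoms: none
Why: Hayashi–Miyaura reaction in which the alkenyl group passes from boron to monovalent rhodium and adds 1,4 to the enone, the (S)-BINAP ligand directing attack to the face that gives the 4aS centre (same sense as in the formation of (S)-3-arylcyclohexanones from cyclohex-2-enone), irrespective of the remote quaternary carbon.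

Step 4
Reactants: 6 (5S)-5-{3-[(tert-butyldimethylsilyl)oxy]prop-1-en-2-yl}-2-ethenyl-2-methylcyclohexan-1-one
Product: 7 (4S)-4-{3-[(tert-butyldimethylsilyl)oxy]prop-1-en-2-yl}-7-ethenyl-7-methyloxepan-2-one (both C7 epimers)
Conditions: (Me3SiO)2, TMSOTf (cat.), CH2Cl2, −78 to −40 °C; pyridine quench
Reagents that add atoms: bis(trimethylsilyl) peroxide, C[Si](C)(C)OO[Si](C)(C)C
Why: Baeyer–Villiger oxidation in which the fully substituted allylic carbon migrates in preference to the CH2 group, under silyl peroxide conditions that do not epoxidise C=C bonds; no stereocentre is created.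

Step 5
Reactants: 7 (4S)-4-{3-[(tert-butyldimethylsilyl)oxy]prop-1-en-2-yl}-7-ethenyl-7-methyloxepan-2-one
Product: 8 (3S,4S)-4-{3-[(tert-butyldimethylsilyl)oxy]prop-1-en-2-yl}-7-ethenyl-7-methyl-3-{[tri(propan-2-yl)silyl]oxymethyl}oxepan-2-one (both C7 epimers)
Conditions: LiN(iPr)2, THF, −78 °C; then (chloromethoxy)tri(propan-2-yl)silane, DMPU, −78 °C
Reagents that add atoms: (chloromethoxy)tri(propan-2-yl)silane (TOM chloride), ClCO[Si](C(C)C)(C(C)C)C(C)C
Why: Alkylation of the lithium lactone enolate with the chloromethyl ether installs C1 at the only enolisable position and anti to the neighbouring C4a substituent, which sets the trans 4a,11a relationship; the enolate is kept cold so that an Ireland–Claisen pathway cannot compete.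

Step 6
Reactants: 8 (3S,4S)-4-{3-[(tert-butyldimethylsilyl)oxy]prop-1-en-2-yl}-7-ethenyl-7-methyl-3-{[tri(propan-2-yl)silyl]oxymethyl}oxepan-2-one
Product: 11 (1Z,6R,7S)-7-{3-[(tert-butyldimethylsilyl)oxy]prop-1-en-2-yl}-1-methyl-5-methylidene-6-{[tri(propan-2-yl)silyl]oxymethyl}cyclonon-1-ene, via methylideneoxepane 9 (not isolated), via cyclononenone 10 (not isolated)
Conditions: Cp2TiMe2 (3 equiv), toluene, 75 °C, dark; then 120 °C (sealed); then Cp2TiMe2 (2 equiv), 75 °C
Reagents that add atoms: dimethyltitanocene, [CH3-].[CH3-].[Ti+4].c1cc[cH-]c1.c1cc[cH-]c1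
Why: Petasis methylenation turns the lactone into the cyclic allyl vinyl ether 9, whose Claisen rearrangement (C9–C10 formed, O–C7 broken, bicyclic chair-like transition state) expands the ring by two carbons to ketone 10 with the ring-enforced Z 7,8-olefin, and the non-basic titanium reagent then methylenates C11 without epimerising C11a.

Step 7
Reactants: 11 (1Z,6R,7S)-7-{3-[(tert-butyldimethylsilyl)oxy]prop-1-en-2-yl}-1-methyl-5-methylidene-6-{[tri(propan-2-yl)silyl]oxymethyl}cyclonon-1-ene
Product: 12 (4aS,7Z,11aR) allylic alcohol: nine-membered ring of 11 with CH2=C4–C12H2OH on C4a and C1H2OSi(iPr)3 on C11a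
Conditions: pyridinium p-toluenesulfonate (cat.), MeOH, 0 °C to rt
Reagents that add atoms: none
Why: Acid-catalysed methanolysis (selective silyl ether cleavage) removes the more labile primary TBS ether and leaves the bulkier triisopropylsilyl ether on C1; the olefins are inert and no stereocentre is involved.

Step 8
Reactants: 12 (4aS,7Z,11aR) allylic alcohol
Product: 13 (4S,4aS,7Z,11aR) epoxy alcohol: C3–O–C4 oxirane with C12H2OH on C4, C1H2OSi(iPr)3 on C11a
Conditions: Ti(OiPr)4 (cat.), L-(+)-diethyl tartrate, t-BuOOH, 4 Å molecular sieves, CH2Cl2, −20 °C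
Reagents that add atoms: tert-butyl hydroperoxide, CC(C)(C)OO
Why: Sharpless epoxidation acts only on the allylic alcohol, so C3=C4 is epoxidised in the presence of the 7,8-olefin and the C19 methylene, and with C1 still silylated no hydroxyl is placed to open the new oxirane; L-(+)-tartrate should give the 4S oxirane, a centre that is erased in step 12.

Step 9
Reactants: 13 (4S,4aS,7Z,11aR) epoxy alcohol
Product: 14 (4S,4aS,7S,8R,11aR) bis-epoxide: 13 with a 7,8-oxirane (ring carbons C6 and C9 cis)
Conditions: Shi ketone (D-fructose-derived 1,2:4,5-di-O-isopropylidene-β-D-erythro-2,3-hexodiulo-2,6-pyranose), KHSO5 (as 2KHSO5·KHSO4·K2SO4), K2CO3, Bu4NHSO4, MeCN–CH2(OMe)2–aq. Na2B4O7, 0 °C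
Reagents that add atoms: potassium peroxymonosulfate, [K+].[O-]S(=O)(=O)OO
Why: Shi epoxidation, in which the chiral dioxirane reacts with the trisubstituted olefin much faster than with the 1,1-disubstituted C19 methylene and, by the spiro transition-state model for trisubstituted olefins (CH carbon C8 becomes R), should give the 7S,8R oxirane under reagent control.

Step 10
Reactants: 14 (4S,4aS,7S,8R,11aR) bis-epoxide
Product: 15 (4S,4aS,7S,8R,11aR) epoxy diol: C1H2OH and C12H2OH free
Conditions: Bu4NF, THF, 0 °C to rt
Reagents that add atoms: none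
Why: Fluoride cleaves the triisopropylsilyl ether (strong Si–F bond) under conditions that leave both oxiranes and the olefin untouched.

Step 11
Reactants: 15 (4S,4aS,7S,8R,11aR) epoxy diol
Product: 16 (4R,4aS,7S,8R,11aR) epoxy dialdehyde: C1 aldehyde on C11a and oxirane-2-carbaldehyde (C12HO on C4) on C4a
Conditions: Dess–Martin periodinane, NaHCO3, CH2Cl2, 0 °C
Reagents that add atoms: none
Why: Dess–Martin oxidation turns both primary alcohols into aldehydes under buffered conditions that should not epimerise C11a, giving the α,β-epoxy aldehyde and the C1 aldehyde together.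

Step 12
Reactants: 16 (4R,4aS,7S,8R,11aR) epoxy dialdehyde
Product: 18 (4aS,7S,8R,11aR) lactol aldehyde: the dihydropyran trans-fused to the nine-membered ring, OH on C1 (both anomers), C12 formyl on C4, via malondialdehyde enol 17 (not isolated)
Conditions: Pd(PPh3)4 (cat.), Ph2PCH2CH2PPh2, toluene, 80 °C
Reagents that add atoms: none
Why: Proposed new method: zerovalent palladium should insert into the strained C4–O bond of the oxirane because it lies alpha to the C12 formyl group, and β-hydride elimination from the resulting O–C3H2 palladium alkoxide followed by return of the hydrogen to C4 isomerises the oxirane to the 2-substituted malondialdehyde 17; the closest known reaction type is the palladium-catalysed isomerisation of α,β-epoxy ketones to β-diketones, here extended to an α,β-epoxy aldehyde. The acidic enol OH of 17 then adds to the C1 aldehyde in a 6-exo-trig closure (O2–C1), which forms the dihydropyran as its lactol. C1 is the only new stereocentre and stays under thermodynamic control (anomer equilibration) until it is fixed in step 13, while C4 becomes trigonal so its configuration in 16 is irrelevant. The step needs chemoselectivity between two oxiranes and two aldehydes: only the oxirane next to a carbonyl is activated for oxidative addition, the isolated 7,8-oxirane is not, and the C1 aldehyde has no leaving group at its α-carbon. Ring-closure regiochemistry is secured because the two formyl arms on C4 are equivalent and only the malondialdehyde, not the C1 aldehyde, is appreciably enolised, so the enol ether can only form as C3=C4. The driving force is release of oxirane strain together with formation of the push–pull β-alkoxy enal.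

Step 13
Reactants: 18 (4aS,7S,8R,11aR) lactol aldehyde
Product: 19 (1R,4aS,7S,8R,11aR) 1-O-acetyl lactol aldehyde
Conditions: Ac2O, Et3N, DMAP (cat.), CH2Cl2, −40 to 0 °C
Reagents that add atoms: acetic anhydride, CC(=O)OC(C)=O
Why: Base-mediated acylation of the equilibrating lactol, in which the equatorial oxygen is the more nucleophilic anomer, should place the acetate trans to the C11a–C11 bond (1R) and so fixes C1.

Step 14
Reactants: 19 (1R,4aS,7S,8R,11aR) 1-O-acetyl lactol aldehyde
Product: 20 (1R,4aS,7S,8R,11aR,12S) homoallylic alcohol: C12 bears OH and CH2CH=CH2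
Conditions: (−)-Ipc2B(allyl), Et2O, −78 °C; then HOCH2CH2NH2, rt
Reagents that add atoms: (−)-B-allyldiisopinocampheylborane, C=CCB([C@@H]1C[C@@H]2C[C@H]([C@H]1C)C2(C)C)[C@@H]1C[C@@H]2C[C@H]([C@H]1C)C2(C)C
Why: Brown allylboration through a chair-like six-membered transition state, in which the isopinocampheyl groups derived from (+)-α-pinene direct the allyl group to the aldehyde face that gives the 12S alcohol (reagent control, same sense as benzaldehyde giving the S alcohol).

Step 15
Reactants: 20 (1R,4aS,7S,8R,11aR,12S) homoallylic alcohol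
Product: 21 (1R,4aS,7S,8R,11aR,12S) 1,12-diacetate with terminal olefin
Conditions: Ac2O, pyridine, DMAP (cat.), CH2Cl2, 0 °C
Reagents that add atoms: acetic anhydride, CC(=O)OC(C)=O
Why: DMAP-catalysed acetylation of the secondary alcohol under basic conditions that spare the acetal acetate, the enol ether and the oxirane; no stereocentre is touched.

Step 16
Reactants: 21 (1R,4aS,7S,8R,11aR,12S) 1,12-diacetate; 22 methyl methacrylate
Product: 23 target, methyl (2E,5S)-5-acetoxy-5-[(1R,4aS,7S,8R,11aR)-1-acetoxy-7,8-epoxy-7-methyl-11-methylidene-dihydropyran-fused cyclononane-4-yl]-2-methylpent-2-enoate (target numbering)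
Conditions: 22 (excess), second-generation Hoveyda–Grubbs catalyst [RuCl2(=CH-C6H4-2-OiPr)(H2IMes)], CH2Cl2, 40 °C
Reagents that add atoms: none
Why: Olefin cross-metathesis between the terminal olefin and excess methyl methacrylate should give the thermodynamically favoured E trisubstituted enoate, while the hindered C19 methylene, the trisubstituted enol ether and the oxirane are not engaged.

**Compound list**

1 | 6-methylcyclohex-2-en-1-one (racemic) | CC1CCC=CC1=O | starting material
2 | acetaldehyde | CC=O | starting material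
3 | 6-(1-hydroxyethyl)-6-methylcyclohex-2-en-1-one (racemic, both diastereomers) | CC(O)C1(C)CCC=CC1=O | intermediate
4 | 6-ethenyl-6-methylcyclohex-2-en-1-one (racemic) | C=CC1(C)CCC=CC1=O | intermediate
5 | tert-butyldimethyl{[2-(4,4,5,5-tetramethyl-1,3,2-dioxaborolan-2-yl)prop-2-en-1-yl]oxy}silane | C=C(CO[Si](C)(C)C(C)(C)C)B1OC(C)(C)C(C)(C)O1 | starting material
6 | (5S)-5-{3-[(tert-butyldimethylsilyl)oxy]prop-1-en-2-yl}-2-ethenyl-2-methylcyclohexan-1-one (both C2 epimers) | O=C1C[C@@H](C(=C)CO[Si](C)(C)C(C)(C)C)CCC1(C)C=C | intermediate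
7 | (4S)-4-{3-[(tert-butyldimethylsilyl)oxy]prop-1-en-2-yl}-7-ethenyl-7-methyloxepan-2-one (both C7 epimers) | O=C1C[C@@H](C(=C)CO[Si](C)(C)C(C)(C)C)CCC(C)(C=C)O1 | intermediate
8 | (3S,4S)-4-{3-[(tert-butyldimethylsilyl)oxy]prop-1-en-2-yl}-7-ethenyl-7-methyl-3-{[tri(propan-2-yl)silyl]oxymethyl}oxepan-2-one (both C7 epimers) | O=C1[C@H](CO[Si](C(C)C)(C(C)C)C(C)C)[C@@H](C(=C)CO[Si](C)(C)C(C)(C)C)CCC(C)(C=C)O1 | intermediate
9 | methylideneoxepane: 8 with the lactone C=O replaced by C=CH2 (3S,4S; both epimers at the vinyl-bearing carbon) | C=C1[C@H](CO[Si](C(C)C)(C(C)C)C(C)C)[C@@H](C(=C)CO[Si](C)(C)C(C)(C)C)CCC(C)(C=C)O1 | intermediate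
10 | (4Z,8S,9S)-8-{3-[(tert-butyldimethylsilyl)oxy]prop-1-en-2-yl}-5-methyl-9-{[tri(propan-2-yl)silyl]oxymethyl}cyclonon-4-en-1-one | O=C1CC/C=C(C)\CC[C@H](C(=C)CO[Si](C)(C)C(C)(C)C)[C@H]1CO[Si](C(C)C)(C(C)C)C(C)C | intermediate
11 | (1Z,6R,7S)-7-{3-[(tert-butyldimethylsilyl)oxy]prop-1-en-2-yl}-1-methyl-5-methylidene-6-{[tri(propan-2-yl)silyl]oxymethyl}cyclonon-1-ene | C=C1CC/C=C(C)\CC[C@H](C(=C)CO[Si](C)(C)C(C)(C)C)[C@H]1CO[Si](C(C)C)(C(C)C)C(C)C | intermediate
12 | (4aS,7Z,11aR) allylic alcohol: 11 with C12H2OH free, C1H2OSi(iPr)3 kept | C=C1CC/C=C(C)\CC[C@H](C(=C)CO)[C@H]1CO[Si](C(C)C)(C(C)C)C(C)C | intermediate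
13 | (4S,4aS,7Z,11aR) epoxy alcohol: C3–O–C4 oxirane bearing C12H2OH | C=C1CC/C=C(C)\CC[C@H]([C@]2(CO)CO2)[C@H]1CO[Si](C(C)C)(C(C)C)C(C)C | intermediate
14 | (4S,4aS,7S,8R,11aR) bis-epoxide: 13 with the 7,8-oxirane | C=C1CC[C@H]2O[C@@]2(C)CC[C@H]([C@]3(CO)CO3)[C@H]1CO[Si](C(C)C)(C(C)C)C(C)C | intermediate
15 | (4S,4aS,7S,8R,11aR) epoxy diol: C1H2OH and C12H2OH free | C=C1CC[C@H]2O[C@@]2(C)CC[C@H]([C@]3(CO)CO3)[C@H]1CO | intermediate
16 | (4R,4aS,7S,8R,11aR) epoxy dialdehyde: C1HO on C11a, oxirane-2-carbaldehyde on C4a | C=C1CC[C@H]2O[C@@]2(C)CC[C@H]([C@]3(C=O)CO3)[C@H]1C=O | intermediate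
17 | (4aS,7S,8R,11aR) malondialdehyde enol: C4(=C3H–OH)(C12HO) on C4a, C1HO on C11a | C=C1CC[C@H]2O[C@@]2(C)CC[C@H](C(C=O)=CO)[C@H]1C=O | intermediate
18 | (4aS,7S,8R,11aR) lactol aldehyde: trans-fused dihydropyran, 1-OH (both anomers), 4-CHO, 7,8-oxirane, C19 methylene | C=C1CC[C@H]2O[C@@]2(C)CC[C@@H]2C(C=O)=COC(O)[C@@H]12 | intermediate
19 | (1R,4aS,7S,8R,11aR) 1-O-acetyl lactol aldehyde | C=C1CC[C@H]2O[C@@]2(C)CC[C@@H]2C(C=O)=CO[C@H](OC(C)=O)[C@@H]12 | intermediate
20 | (1R,4aS,7S,8R,11aR,12S) homoallylic alcohol (C12: OH, CH2CH=CH2) | C=C1CC[C@H]2O[C@@]2(C)CC[C@@H]2C([C@H](CC=C)O)=CO[C@H](OC(C)=O)[C@@H]12 | intermediate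
21 | (1R,4aS,7S,8R,11aR,12S) 1,12-diacetate with terminal olefin | C=C1CC[C@H]2O[C@@]2(C)CC[C@@H]2C([C@H](CC=C)OC(C)=O)=CO[C@H](OC(C)=O)[C@@H]12 | intermediate
22 | methyl methacrylate | C=C(C)C(=O)OC | starting material
23 | target, (1R,4aS,7S,8R,11aR,12S,14E) | C=C1CC[C@H]2O[C@@]2(C)CC[C@@H]2C([C@H](C/C=C(\C)C(=O)OC)OC(C)=O)=CO[C@H](OC(C)=O)[C@@H]12 | target

**Step count and risks**

Total step count: 16. Longest linear sequence: 16 steps (from 1).

Steps most likely to fail:

Step 12 (the proposed new method). Oxidative addition may be too slow at the fully substituted C4, or palladium may decarbonylate the aldehydes or move the β,γ-unsaturated C1 aldehyde into conjugation. The fallback reaches the same 1,3-dialdehyde by known reactions through a 1,3-diol. It sets out from 13: Cp2TiCl (trivalent titanium, from Cp2TiCl2 and Mn) with 1,4-cyclohexadiene opens the oxirane homolytically at C4 and reduces the tertiary radical, which gives the 2-substituted propane-1,3-diol F1. Shi epoxidation as in step 9 gives the 7,8-epoxy diol F2, and Bu4NF gives the triol F3. Dess–Martin oxidation of the three primary alcohols gives the trialdehyde, which is 17 and closes to 18, where the route is rejoined.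

Step 6. The thermal rearrangement may be outrun by ionisation of the tertiary allylic ether (elimination or 1,3-shift), or Z geometry may erode at the temperature needed. The fallback sets out from 8: methylenation alone at 65 °C with isolation of 9, then Al(iBu)3 in CH2Cl2 at −78 °C, which promotes the rearrangement at low temperature through the aluminium-complexed ether and reduces the new ketone in situ to the cyclononenol F4. Dess–Martin oxidation gives 10, and a separate Petasis methylenation rejoins the route at 11.

Step 4. The Lewis acid may ionise the tertiary allylic lactone as it forms, or trigger a carbonyl–ene closure of the activated ketone onto the 1,1-disubstituted olefin. The fallback accepts oxidation of that olefin instead. It sets out from 6: mCPBA (excess, NaHCO3) carries out the Baeyer–Villiger oxidation and epoxidises the 1,1-disubstituted olefin together, which gives the epoxy lactone F5 as C4 epimers (this oxirane is the one needed later). Alkylation as in step 5 gives the alkylated epoxy lactone F6, and the sequence of step 6 gives the nine-membered oxirane F7. Buffered Bu4NF removes only the TBS ether and rejoins the route at 13, as both C4 epimers; step 8 is then not needed, and the mixture is of no consequence because C4 becomes trigonal in step 12.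

**Further compounds**

F1 | step 12 | (4aS,7Z,11aR) 1,3-diol: C4H(C3H2OH)(C12H2OH) on C4a, C1H2OSi(iPr)3 on C11a | C=C1CC/C=C(C)\CC[C@H](C(CO)CO)[C@H]1CO[Si](C(C)C)(C(C)C)C(C)C
F2 | step 12 | (4aS,7S,8R,11aR) 7,8-epoxy 1,3-diol, C1 still silylated | C=C1CC[C@H]2O[C@@]2(C)CC[C@H](C(CO)CO)[C@H]1CO[Si](C(C)C)(C(C)C)C(C)C
F3 | step 12 | (4aS,7S,8R,11aR) 7,8-epoxy triol (C1, C3, C12 carbinols) | C=C1CC[C@H]2O[C@@]2(C)CC[C@H](C(CO)CO)[C@H]1CO
F4 | step 6 | cyclononenol: 10 with C11 carbinol in place of the ketone (both C11 epimers) | OC1CC/C=C(C)\CC[C@H](C(=C)CO[Si](C)(C)C(C)(C)C)[C@H]1CO[Si](C(C)C)(C(C)C)C(C)C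
F5 | step 4 | epoxy lactone: 7 with the side-chain olefin as C3–O–C4 oxirane (both C4 and C7 epimers) | O=C1C[C@@H](C2(CO[Si](C)(C)C(C)(C)C)CO2)CCC(C)(C=C)O1
F6 | step 4 | alkylated epoxy lactone: F5 with CH2OSi(iPr)3 on C11a, trans to C4a substituent | O=C1[C@H](CO[Si](C(C)C)(C(C)C)C(C)C)[C@@H](C2(CO[Si](C)(C)C(C)(C)C)CO2)CCC(C)(C=C)O1
F7 | step 4 | nine-membered oxirane: 11 with the side-chain olefin as C3–O–C4 oxirane (both C4 epimers) | C=C1CC/C=C(C)\CC[C@H](C2(CO[Si](C)(C)C(C)(C)C)CO2)[C@H]1CO[Si](C(C)C)(C(C)C)C(C)C
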